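## Structural features

The target is a 2,3-dihydro-1-benzofuran whose benzene ring is fully substituted. It carries hydroxyl groups at C4 and C6, an acetyl group between them at C5, the ring oxygen O1 on C7a, and at C7 a methylene bridge to C3 of a 6-ethyl-4-hydroxy-5-methyl-2-pyranone. C2 bears a 6-methylhepta-1,5-dien-2-yl group and is the only stereocentre (R). No other stereocentre stands next to it, so nothing in the molecule can relay its configuration. This carbon is at once an aryl ether carbon, allylic to a 1,1-disubstituted alkene and homobenzylic, so it is exposed to ionisation under acid and to ring-opening elimination under strong base. The fragile groups are the two alkenes (acid, electrophiles and hydrogenation are excluded), the air-sensitive acylphloroglucinol ring, the vinylogous acid of the pyranone, and the doubly activated methylene bridge, which acid or hot base can cleave or scramble. The real difficulty is therefore twofold: one isolated, labile stereocentre, and a hexasubstituted arene on which every position must be addressed regioselectively. The key step exploits the fact that C2 is bonded to one CH2–aryl carbon (C3), one alkenyl carbon (C1') and one oxygen (O1). That is the pattern of a carbon inserted into the C–B bond of a benzylboronic ester, alkylated by an alkenyl nucleophile and then oxidised at boron. A symmetrical 2,4,6-trifluorophenyl ring then supplies the leaving group for closure of O1 onto C7a and the handles for the C4 and C6 oxygens.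

## Logic of the disconnections

27 ⇒ 21 + 24. Both bonds of the bridging methylene are cut (C7–CH2 and CH2–C3 of the pyranone). The bridge is the most labile linkage and the pyranone would not survive the organometallic steps, so it is added last. This splits the molecule into two pieces of similar size. The forward step must load the one-carbon unit onto 24 first (25, then 26), so that 21 meets only the electrophile and homodimers are avoided.

24 ⇒ 23 ⇒ 22. The pyranone is cut at C4–C5 and O1–C2, which reveals a malonyl unit and the enol of a symmetrical ketone. The ketone is symmetrical, so its enol derivative 23 has no regiochemical ambiguity. The forward step needs C-acylation before lactonisation.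

21 ⇒ 20 ⇒ 18. The C4–O and C6–O bonds are traced back to C–F bonds. The C5 acetyl group is ortho to both, so each fluorine can be displaced by an alkoxide. A 2-silylethyl alkoxide is chosen because fluoride later releases the phenols without acid, base-labile esters or hydrogen. The demand is that both displacements go, the second at the crowded C4.

18 ⇒ 16 (through 17). The C5–acetyl bond is cut. C5 lies between two fluorines and carries the most acidic hydrogen of 16, so lithiation and acylation place the ketone without any directing group. The forward step needs low temperature, so that 17 does not lose fluoride, and an acyl donor that stops at the ketone.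

16 ⇒ 15. The O1–C7a bond is cut. The alkoxide of 15 can displace an ortho fluorine; both ortho fluorines are equivalent, so there is no regiochemical choice, and the C2–O bond is never broken. The demand is an aromatic substitution on a ring activated only by fluorine.

15 ⇒ 14. The C2–O bond is traced to a C2–B bond. Oxidation of boron is stereoretentive, so the problem of the stereocentre becomes that of a secondary allylic boronic ester.

14 ⇒ 5 + 11 + 10 (through 12 and 13). The C3–C2 and C2–C1' bonds are cut, and C2 becomes the carbon of 11. This is the strategic simplification: a benzylboronic ester, a one-carbon linchpin and an alkenyl nucleophile, with the chiral diol on boron as the only source of asymmetry. Both 1,2-shifts must be stereospecific and the first must be diastereoselective. Compound 5 keeps three fluorines and no oxygen because the ring must not offer any electrophilic or acidic function to 12 or 10.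

5 ⇒ 1 + 2 (through 3 and 4). The benzylic C–B bond and the two B–O bonds are cut. This leads to a commercial benzyl bromide and a commercial C2-symmetric diol.

10 ⇒ 9 ⇒ 7 ⇒ 6 (through 8). The C–Mg bond goes back to a C–Br bond, and this to the methyl ketone through its arenesulfonyl hydrazone. A Shapiro reaction places the metal on the carbonyl carbon and the double bond toward the methyl group. The purified bromide 9 is preferred to a direct lithium-to-magnesium exchange on 8, so that no sulfinate or excess alkyllithium enters the key step.

## Other disconnections considered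

Alternative 1: The cut removes both bonds by which the dihydrofuran ring hangs on the arene, C3a–C3 and C7a–O1. It leads to the aryl iodide A2 (iodine on the future C7a, hydrogen on the future C3a, the bridged pyranone already at C7) and the terminal epoxide A3, whose CH2 becomes C3 and whose oxygen becomes O1.
- Forward step: with Pd(OAc)2 and norbornene (Catellani reaction), zerovalent palladium would insert into the C–I bond and norbornene would relay the metal to the free ortho position. The resulting palladacycle would open the epoxide at its CH2 end. After extrusion of norbornene the tethered alkoxide would close onto the ipso carbon by C–O reductive elimination to give A1.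
- In favour: the ring is annulated in one convergent operation. The stereocentre comes with the epoxide and its C–O bond is never broken. The aromatic oxygens are present from the start, so no fluorine has to be exchanged. On convergence and on bonds formed in the key step it is the better plan.
- Against: A2 is a hexasubstituted, electron-rich iodide flanked by a bulky benzylic group and carrying an enolisable ketone and a pyranone, so both oxidative addition and ortho palladation would be crowded. A3 has a fully substituted silyloxy carbon next to the reacting epoxide and needs its own asymmetric synthesis. After A1, a Peterson elimination and the acidic removal of three methoxymethyl groups, beside two acid-sensitive alkenes, still stand before 27.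
- Comparison: stereocontrol is equal (reagent-controlled, then untouched). Mechanistically the chosen plan rests on two stereospecific 1,2-shifts of simple groups, whereas this one asks a multi-event palladium relay to tolerate a very dense substrate. In step count, the preparation of A2 and A3 is expected to outweigh the steps saved after the key step.

Alternative 2: The benzene ring itself is cut at C4–C5. This turns A4 into the dihydrofuran ester A5, a 4,5-dihydrofuran with the stereocentre and the diene side chain at its sp3 carbon, a methyl ester on the future C3a and a 2,4-dioxopentyl arm on the future C7a.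
- Forward step: base would form the carbanion between the two ketones, which attacks the ester in a 6-exo-trig Claisen (Dieckmann-type) closure. Loss of methoxide and enolisation of both ring carbonyls would aromatise to A4, which is the same compound as 21.
- In favour: all ring oxygens and the acetyl group arrive in their final place and oxidation state, without protecting groups or aromatic substitution. Aromatisation is a strong driving force. The route would join the chosen one at 21. On protecting-group economy and on avoiding the twofold fluoride displacement it is the better plan.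
- Against: A5 is a polycarbonyl compound with several acidic sites and nucleophilic oxygens. O-acylation to a pyranone, aldol pathways and base-induced opening of the dihydrofuran (β-elimination of the ring oxygen from the vinylogous ester) can compete with the desired C-acylation. The cut does nothing for the stereocentre, which would have to be installed in A5 by a separate asymmetric step.
- Comparison: structurally the chosen plan keeps a commercial arene intact, while this one builds it. Mechanistically both close rings by polar addition–elimination and are equal in kind, but the chosen plan has fewer competing pathways. In step economy they are about equal at best: the steps from 16 to 21 are saved, but A5 must be assembled from several pieces together with its stereocentre.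

Alternative 3: The cut takes the acetyl carbon from C5 and the oxygen from C6 together, leading from A6 to the ortho-silyl aryl triflate A7 and acetic acid.
- Forward step: fluoride would unmask the C5–C6 aryne. Acetate adds through oxygen at C6, the carbon remote from the C4 alkoxy group. The aryl anion at C5 then attacks the ester carbonyl, and the four-membered intermediate opens to the ortho-hydroxyaryl ketone A6.
- In favour: two neighbouring substituents are set in one mild step that spares the alkenes and the C2 ether. The regiochemistry follows from the inductive effect of the C4 oxygen and is as dependable as the lithiation between two fluorines in the chosen plan. On regiocontrol it is equal, and on mildness the better.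
- Against: A7 already contains the dihydrobenzofuran with its stereocentre, so the cut leaves the real difficulty unsolved. It adds the task of placing silyl, triflate and methoxymethoxy groups on three neighbouring carbons. Simple O-arylation followed by protonation, without the acyl shift, is a plausible competing course with a small acid. The methoxymethyl ether must later be removed with acid.
- Comparison: it is a functional-group tactic and not a skeletal strategy. It is expected to be longer than the chosen plan, because the steps to A7 replace only the acetylation and one of the two fluoride displacements.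

Key step: step 5

Remark on the chemistry: the (R,R)-diol is taken to give the (S)-α-chloro boronic ester 13, the normal sense of this homologation; inversion by the alkenyl group then gives (R)-14 and, after retentive oxidation, the R configuration at C2 of 27 (the descriptors of 5, 13, 14, 15 and 27 were checked against their SMILES and agree).

Step 1
Reactants: 1 2,4,6-trifluorobenzyl bromide; 2 (1R,2R)-1,2-dicyclohexylethane-1,2-diol
Product: 5 (4R,5R)-4,5-dicyclohexyl-2-[(2,4,6-trifluorophenyl)methyl]-1,3,2-dioxaborolane, via (2,4,6-trifluorobenzyl)magnesium bromide 3 (not isolated), via (2,4,6-trifluorobenzyl)boronic acid 4 (not isolated)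
Conditions: Mg turnings, Et2O, 0 °C (slow addition of 1); B(OMe)3, −78 °C → rt; 1 M HCl, 0 °C; Et2O extract, 2, MgSO4, rt
Reagents that add atoms: trimethyl borate, COB(OC)OC
Why: Magnesium insertion into the benzylic C–Br bond at high dilution limits Wurtz coupling, the Grignard reagent 3 is borylated by the borate ester, and the crude boronic acid 4 condenses with the 1,2-diol to a hindered, hydrolytically robust cyclic ester (Grignard borylation, then boronic ester condensation); the diol stereocentres are carried in unchanged.

Step 2
Reactants: 6 6-methylhept-5-en-2-one
Product: 7 (E)-N'-(6-methylhept-5-en-2-ylidene)-2,4,6-tri(propan-2-yl)benzenesulfonohydrazide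
Conditions: 2,4,6-iPr3C6H2SO2NHNH2 (1.0 equiv), MeOH, cat. HCl, rt
Reagents that add atoms: 2,4,6-tri(propan-2-yl)benzenesulfonohydrazide, CC(C)c1cc(C(C)C)c(S(=O)(=O)NN)c(C(C)C)c1
Why: Acid-catalysed condensation of a ketone with a sulfonyl hydrazide; the E hydrazone, with the sulfonamide nitrogen syn to the methyl group, should predominate and crystallise.

Step 3
Reactants: 7 (E)-N'-(6-methylhept-5-en-2-ylidene)-2,4,6-tri(propan-2-yl)benzenesulfonohydrazide
Product: 9 2-bromo-6-methylhepta-1,5-diene, via (6-methylhepta-1,5-dien-2-yl)lithium 8 (not isolated)
Conditions: n-BuLi (2.1 equiv), THF, −78 °C, then 0 °C until N2 evolution stops; BrCH2CH2Br, −78 °C → rt; distillation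
Reagents that add atoms: 1,2-dibromoethane, BrCCBr
Why: Shapiro reaction: the hydrazone dianion forms by deprotonation of the methyl group syn to the sulfonamide nitrogen and loses arenesulfinate and N2 to give the 2-lithio-1-alkene 8, which takes bromine from 1,2-dibromoethane with release of ethene; the trisubstituted alkene is not touched.

Step 4
Reactants: 9 2-bromo-6-methylhepta-1,5-diene
Product: 10 (6-methylhepta-1,5-dien-2-yl)magnesium bromide (THF solution, titrated and used at once)
Conditions: Mg turnings (I2 crystal), THF, rt → 40 °C
Reagents that add atoms: magnesium, [Mg]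
Why: Direct insertion of magnesium into the alkenyl C–Br bond, as for other 2-bromo-1-alkenes; a purified bromide gives a reagent free of sulfinate and alkyllithium.

Step 5
Reactants: 5 (4R,5R)-4,5-dicyclohexyl-2-[(2,4,6-trifluorophenyl)methyl]-1,3,2-dioxaborolane; 11 dichloromethane; 10 (6-methylhepta-1,5-dien-2-yl)magnesium bromide
Product: 14 (4R,5R)-4,5-dicyclohexyl-2-[(2R)-7-methyl-3-methylidene-1-(2,4,6-trifluorophenyl)oct-6-en-2-yl]-1,3,2-dioxaborolane, via (dichloromethyl)lithium 12 (not isolated), via (1S)-α-chloro boronic ester 13 (not isolated)
Conditions: 11 (3 equiv), n-BuLi (1.2 equiv), THF, −100 °C; 5; ZnCl2 (1.1 equiv), −100 °C → rt; 10 (2.5 equiv), −78 °C → rt; aq. NH4Cl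
Reagents that add atoms: none
Why: (Dichloromethyl)lithium 12, made from 11 and n-BuLi at −100 °C, adds to the boron of 5 to give a tetracoordinate borate, and on warming with ZnCl2 the benzyl group shifts from boron to carbon with loss of one of the two diastereotopic chlorides, giving 13. Reagent 10 then forms a second borate and the alkenyl group migrates anti to the remaining C–Cl bond, so that this carbon is inverted and 14 results. The closest known reaction type is the Matteson homologation of diol boronic esters with LiCHCl2 and ZnCl2 followed by displacement of chloride by a Grignard reagent, established for benzyl as first and alkenyl as second migrating group. No ring is closed; the two skeletal bonds C3–C2 and C2–C1' and one stereocentre are made. The stereocentre is controlled by the C2-symmetric (R,R)-diol on boron, which together with zinc coordination decides which chloride leaves and so gives (S)-13, and the stereospecific second shift converts this into (R)-14. The step needs attack of 12 at boron rather than deprotonation of the ring C–H flanked by two fluorines, which preformed 12 at −100 °C in the absence of an amide base should secure. It also needs 10 in excess over ZnCl2 so that the alkenyl group reaches boron, while zinc binds free chloride and suppresses epimerisation of 13. The trifluorophenyl ring offers no electrophilic group to either organometallic, and 14 is worked up cold and oxidised without delay to forestall allylic boron migration.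

Step 6
Reactants: 14 (4R,5R)-4,5-dicyclohexyl-2-[(2R)-7-methyl-3-methylidene-1-(2,4,6-trifluorophenyl)oct-6-en-2-yl]-1,3,2-dioxaborolane
Product: 15 (2R)-7-methyl-3-methylidene-1-(2,4,6-trifluorophenyl)oct-6-en-2-ol
Conditions: 30% H2O2, 2 M NaOH, THF, 0 °C → rt
Reagents that add atoms: hydrogen peroxide, OO
Why: Oxidation of the C–B bond: hydroperoxide adds to boron and carbon migrates from boron to oxygen with retention, so (R)-14 gives the (R)-allylic alcohol; alkaline peroxide does not epoxidise isolated alkenes, and diol 2 is recovered.

Step 7
Reactants: 15 (2R)-7-methyl-3-methylidene-1-(2,4,6-trifluorophenyl)oct-6-en-2-ol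
Product: 16 (2R)-4,6-difluoro-2-(6-methylhepta-1,5-dien-2-yl)-2,3-dihydro-1-benzofuran
Conditions: KOtBu (1.3 equiv), THF, 0 → 60 °C
Reagents that add atoms: none
Why: Intramolecular nucleophilic aromatic substitution (5-exo addition–elimination) of the potassium alkoxide on an ortho fluorine activated by two meta fluorines; the two ortho fluorines are equivalent, so only one product can form, and the C2–O bond is not broken, so the R configuration is kept.

Step 8
Reactants: 16 (2R)-4,6-difluoro-2-(6-methylhepta-1,5-dien-2-yl)-2,3-dihydro-1-benzofuran
Product: 18 1-[(2R)-4,6-difluoro-2-(6-methylhepta-1,5-dien-2-yl)-2,3-dihydro-1-benzofuran-5-yl]ethanone, via C5 aryllithium 17 (not isolated)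
Conditions: LiN(iPr)2 (1.1 equiv), THF, −78 °C; MeC(O)N(OMe)Me, −78 → 0 °C; aq. NH4Cl
Reagents that add atoms: N-methoxy-N-methylacetamide, CC(=O)N(C)OC
Why: Directed ortho metalation at C5, the C–H flanked by two fluorines and therefore the most acidic (the site selectivity known for 3,5-difluoroalkoxybenzenes), followed by acylation with an N-methoxy-N-methylamide, whose chelated tetrahedral adduct prevents over-addition; at −78 °C the aryllithium 17 should not lose LiF and the benzylic and allylic hydrogens are left alone.

Step 9
Reactants: 18 1-[(2R)-4,6-difluoro-2-(6-methylhepta-1,5-dien-2-yl)-2,3-dihydro-1-benzofuran-5-yl]ethanone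
Product: 20 1-[(2R)-2-(6-methylhepta-1,5-dien-2-yl)-4,6-bis[2-(trimethylsilyl)ethoxy]-2,3-dihydro-1-benzofuran-5-yl]ethanone, via C6 mono(silylethyl) ether 19 (not isolated)
Conditions: Me3SiCH2CH2OH (10 equiv), NaH (3 equiv), THF, 0 → 65 °C
Reagents that add atoms: 2-(trimethylsilyl)ethanol, C[Si](C)(C)CCO
Why: Two nucleophilic aromatic substitutions of fluorine ortho to the acetyl group, which stabilises each anionic adduct; the less hindered C6 fluorine should go first (19) and the C4 fluorine on heating, and the excess of free alcohol keeps the ketone from being held as its unreactive enolate.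

Step 10
Reactants: 20 1-[(2R)-2-(6-methylhepta-1,5-dien-2-yl)-4,6-bis[2-(trimethylsilyl)ethoxy]-2,3-dihydro-1-benzofuran-5-yl]ethanone
Product: 21 1-[(2R)-4,6-dihydroxy-2-(6-methylhepta-1,5-dien-2-yl)-2,3-dihydro-1-benzofuran-5-yl]ethanone
Conditions: Bu4NF (4 equiv), THF, 0 → 50 °C; degassed aq. NH4Cl
Reagents that add atoms: none
Why: Fluoride attacks silicon and each 2-silylethyl ether fragments by β-elimination to ethene, Me3SiF and the aryloxide, which as an ortho-acyl phenoxide is a good leaving group; alkenes, ketone and the C2 ether are inert to fluoride.

Step 11
Reactants: 22 pentan-3-one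
Product: 23 (Z)-trimethyl(pent-2-en-3-yloxy)silane
Conditions: Me3SiOTf (1.1 equiv), Et3N (1.3 equiv), Et2O, 0 °C → rt
Reagents that add atoms: trimethylsilyl trifluoromethanesulfonate, C[Si](C)(C)OS(=O)(=O)C(F)(F)F
Why: Soft enolisation and O-silylation of a symmetrical ketone; only one regioisomer is possible and the alkene geometry is of no consequence for step 12.

Step 12
Reactants: 23 (Z)-trimethyl(pent-2-en-3-yloxy)silane
Product: 24 6-ethyl-4-hydroxy-5-methyl-2H-pyran-2-one
Conditions: ClC(O)CH2C(O)Cl (1.0 equiv), Et2O, −78 °C → rt
Reagents that add atoms: malonyl dichloride, O=C(Cl)CC(Cl)=O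
Why: Cyclocondensation: the silyl enol ether is C-acylated by one acid chloride group of malonyl dichloride and the enol oxygen of the resulting diketo acid chloride closes the lactone, giving the 4-hydroxy-2-pyranone with ethyl at C6 and methyl at C5.

Step 13
Reactants: 21 1-[(2R)-4,6-dihydroxy-2-(6-methylhepta-1,5-dien-2-yl)-2,3-dihydro-1-benzofuran-5-yl]ethanone; 24 6-ethyl-4-hydroxy-5-methyl-2H-pyran-2-one
Product: 27 3-{[(2R)-5-acetyl-4,6-dihydroxy-2-(6-methylhepta-1,5-dien-2-yl)-2,3-dihydro-1-benzofuran-7-yl]methyl}-6-ethyl-4-hydroxy-5-methyl-2H-pyran-2-one, via pyranone Mannich base 25 (not isolated), via 3-methylidene pyrandione 26 (not isolated)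
Conditions: 24, [Me2N=CH2]I (1.0 equiv), MeCN, rt; then 21 (1.0 equiv), 60 °C
Reagents that add atoms: dimethylmethylideneammonium iodide, C[N+](C)=C.[I-]
Why: Mannich reaction at C3 of the pyranone gives 25, which on warming loses dimethylamine to the Michael acceptor 26; this is captured by C7 of 21, the only unsubstituted ring carbon and ortho to a phenol (Friedel–Crafts-type conjugate addition), and because 24 is consumed before 21 is added the symmetrical bis-pyranone should be avoided; C2 is not involved and the medium stays near neutral.

## Compound list

1 | 2,4,6-trifluorobenzyl bromide | Fc1cc(F)c(CBr)c(F)c1 | starting material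
2 | (1R,2R)-1,2-dicyclohexylethane-1,2-diol | O[C@H](C1CCCCC1)[C@H](O)C1CCCCC1 | starting material
3 | (2,4,6-trifluorobenzyl)magnesium bromide | Fc1cc(F)c(C[Mg]Br)c(F)c1 | intermediate
4 | (2,4,6-trifluorobenzyl)boronic acid | OB(O)Cc1c(F)cc(F)cc1F | intermediate
5 | (4R,5R)-4,5-dicyclohexyl-2-[(2,4,6-trifluorophenyl)methyl]-1,3,2-dioxaborolane | Fc1cc(F)c(CB2O[C@H](C3CCCCC3)[C@@H](C3CCCCC3)O2)c(F)c1 | intermediate
6 | 6-methylhept-5-en-2-one | CC(=O)CCC=C(C)C | starting material
7 | (E)-N'-(6-methylhept-5-en-2-ylidene)-2,4,6-tri(propan-2-yl)benzenesulfonohydrazide | C/C(CCC=C(C)C)=N\NS(=O)(=O)c1c(C(C)C)cc(C(C)C)cc1C(C)C | intermediate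
8 | (6-methylhepta-1,5-dien-2-yl)lithium | [Li]C(=C)CCC=C(C)C | intermediate
9 | 2-bromo-6-methylhepta-1,5-diene | C=C(Br)CCC=C(C)C | intermediate
10 | (6-methylhepta-1,5-dien-2-yl)magnesium bromide | C=C([Mg]Br)CCC=C(C)C | intermediate
11 | dichloromethane | ClCCl | starting material
12 | (dichloromethyl)lithium | [Li]C(Cl)Cl | intermediate
13 | (4R,5R)-2-[(1S)-1-chloro-2-(2,4,6-trifluorophenyl)ethyl]-4,5-dicyclohexyl-1,3,2-dioxaborolane | Cl[C@H](Cc1c(F)cc(F)cc1F)B1O[C@H](C2CCCCC2)[C@@H](C2CCCCC2)O1 | intermediate
14 | (4R,5R)-4,5-dicyclohexyl-2-[(2R)-7-methyl-3-methylidene-1-(2,4,6-trifluorophenyl)oct-6-en-2-yl]-1,3,2-dioxaborolane | C=C(CCC=C(C)C)[C@@H](Cc1c(F)cc(F)cc1F)B1O[C@H](C2CCCCC2)[C@@H](C2CCCCC2)O1 | intermediate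
15 | (2R)-7-methyl-3-methylidene-1-(2,4,6-trifluorophenyl)oct-6-en-2-ol | C=C(CCC=C(C)C)[C@@H](Cc1c(F)cc(F)cc1F)O | intermediate
16 | (2R)-4,6-difluoro-2-(6-methylhepta-1,5-dien-2-yl)-2,3-dihydro-1-benzofuran | C=C(CCC=C(C)C)[C@H]1Cc2c(F)cc(F)cc2O1 | intermediate
17 | [(2R)-4,6-difluoro-2-(6-methylhepta-1,5-dien-2-yl)-2,3-dihydro-1-benzofuran-5-yl]lithium | C=C(CCC=C(C)C)[C@H]1Cc2c(F)c([Li])c(F)cc2O1 | intermediate
18 | 1-[(2R)-4,6-difluoro-2-(6-methylhepta-1,5-dien-2-yl)-2,3-dihydro-1-benzofuran-5-yl]ethanone | C=C(CCC=C(C)C)[C@H]1Cc2c(F)c(C(C)=O)c(F)cc2O1 | intermediate
19 | 1-[(2R)-4-fluoro-2-(6-methylhepta-1,5-dien-2-yl)-6-[2-(trimethylsilyl)ethoxy]-2,3-dihydro-1-benzofuran-5-yl]ethanone (expected regioisomer; the C4 mono-ether would converge on 20 as well) | C=C(CCC=C(C)C)[C@H]1Cc2c(F)c(C(C)=O)c(OCC[Si](C)(C)C)cc2O1 | intermediate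
20 | 1-[(2R)-2-(6-methylhepta-1,5-dien-2-yl)-4,6-bis[2-(trimethylsilyl)ethoxy]-2,3-dihydro-1-benzofuran-5-yl]ethanone | C=C(CCC=C(C)C)[C@H]1Cc2c(OCC[Si](C)(C)C)c(C(C)=O)c(OCC[Si](C)(C)C)cc2O1 | intermediate
21 | 1-[(2R)-4,6-dihydroxy-2-(6-methylhepta-1,5-dien-2-yl)-2,3-dihydro-1-benzofuran-5-yl]ethanone | C=C(CCC=C(C)C)[C@H]1Cc2c(O)c(C(C)=O)c(O)cc2O1 | intermediate
22 | pentan-3-one | CCC(=O)CC | starting material
23 | (Z)-trimethyl(pent-2-en-3-yloxy)silane | C/C=C(/CC)O[Si](C)(C)C | intermediate
24 | 6-ethyl-4-hydroxy-5-methyl-2H-pyran-2-one | CCc1oc(=O)cc(O)c1C | intermediate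
25 | 3-[(dimethylamino)methyl]-6-ethyl-4-hydroxy-5-methyl-2H-pyran-2-one | CCc1oc(=O)c(CN(C)C)c(O)c1C | intermediate
26 | 6-ethyl-5-methyl-3-methylidene-2H-pyran-2,4(3H)-dione | CCC1=C(C)C(=O)C(=C)C(=O)O1 | intermediate
27 | 3-{[(2R)-5-acetyl-4,6-dihydroxy-2-(6-methylhepta-1,5-dien-2-yl)-2,3-dihydro-1-benzofuran-7-yl]methyl}-6-ethyl-4-hydroxy-5-methyl-2H-pyran-2-one | C=C(CCC=C(C)C)[C@H]1Cc2c(O)c(C(C)=O)c(O)c(Cc3c(O)c(C)c(CC)oc3=O)c2O1 | target

## Step count and least certain steps

Total: 13 steps. Longest linear sequence: 10 steps (6 → 7 → 9 → 10 → 14 → 15 → 16 → 18 → 20 → 21 → 27, that is steps 2, 3, 4, 5, 6, 7, 8, 9, 10 and 13). The branch from 1 joins at step 5 and the branch from 22 at step 13.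

Step 5 (key step). What may go wrong:
- deprotonation of the acidic ring or benzylic C–H of 5 by 12, in competition with addition to boron;
- transmetalation of 10 to zinc, so that the second borate forms slowly and 13 is left over or loses HCl;
- chloride-induced epimerisation of 13, eroding the diastereoselectivity;
- allylic migration of boron in 14 before oxidation.

Fallback: setting out from 10, addition to N-methoxy-N-methyl-2-(2,4,6-trifluorophenyl)acetamide F1 (from commercial (2,4,6-trifluorophenyl)acetic acid, N,O-dimethylhydroxylamine hydrochloride and a carbodiimide) at −20 °C would give the enone 7-methyl-3-methylidene-1-(2,4,6-trifluorophenyl)oct-6-en-2-one F2. Corey–Bakshi–Shibata reduction with (S)-2-methyl-CBS-oxazaborolidine and BH3·SMe2, with the α-branched alkenyl group taken as the larger substituent, should then give the (R)-alcohol and come back to the route at 15. The stereocentre is then set by catalyst-controlled hydride delivery instead of by boron.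

Step 9. What may go wrong:
- enolisation of the methyl ketone, which holds the substrate as an unreactive enolate;
- stalling of the second displacement at 19, because C4 is crowded and the carbonyl, now flanked by two ortho substituents, is twisted out of conjugation;
- on prolonged heating, aldol self-condensation or alkoxide attack at C7a (para to the acetyl group) with opening of the ring.

Fallback: setting out from 16, lithiation as in step 8 and capture of 17 with 4-methylbenzenesulfonyl cyanide would give (2R)-4,6-difluoro-2-(6-methylhepta-1,5-dien-2-yl)-2,3-dihydro-1-benzofuran-5-carbonitrile F3. Its linear, non-enolisable nitrile should allow both fluorines to be displaced by sodium 2-(trimethylsilyl)ethanolate, giving (2R)-2-(6-methylhepta-1,5-dien-2-yl)-4,6-bis[2-(trimethylsilyl)ethoxy]-2,3-dihydro-1-benzofuran-5-carbonitrile F4. Addition of MeLi and hydrolysis of the ketimine with cold dilute HCl would come back to the route at 20.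

Step 7. What may go wrong: slow attack on a ring activated only by fluorine, so that the hot basic medium isomerises the allylic alkoxide or tert-butoxide substitutes intermolecularly.

Fallback: setting out from 15, two equivalents of LiN(iPr)2 at −78 °C (alkoxide, then lithiation between two ring fluorines) and N-methoxy-N-methylacetamide would give 1-{2,4,6-trifluoro-3-[(2R)-2-hydroxy-7-methyl-3-methylideneoct-6-en-1-yl]phenyl}ethanone F5. Its alkoxide (KOtBu, THF, 0 °C) should close readily onto the fluorine para to the acetyl group, now activated and the less hindered of the two fluorines next to the tether. This comes back to the route at 18, bypassing 16 and step 8. The price is a regiochemical choice: closure onto the fluorine between tether and acetyl group would give the 7-acetyl isomer, which would have to be separated.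

Step 10. What may go wrong: incomplete loss of the second silylethyl group once the first phenoxide has formed (the ring becomes electron-rich and the remaining aryloxide a poorer leaving group), and oxidative or base-mediated degradation of the acylphloroglucinol at the temperature then needed.

Fallback: setting out from 18, the same twofold substitution with sodium prop-2-en-1-olate in allyl alcohol–THF would give 1-[(2R)-2-(6-methylhepta-1,5-dien-2-yl)-4,6-bis(prop-2-en-1-yloxy)-2,3-dihydro-1-benzofuran-5-yl]ethanone F6. Allyl transfer to morpholine with catalytic Pd(PPh3)4 at rt would come back to the route at 21. The unsubstituted O-allyl groups are expected to ionise much faster than the substituted, cyclic allylic ether at C2.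

Step 13. What may go wrong: capture of 26 by residual 24 (symmetrical bis-pyranone) or by a phenolic oxygen of 21, double alkylation, and reversible cleavage of the methylene bridge on long heating, which would scramble the partners.

Fallback: setting out from 21, aminomethylation at C7 with the same iminium salt would give 1-[(2R)-7-[(dimethylamino)methyl]-4,6-dihydroxy-2-(6-methylhepta-1,5-dien-2-yl)-2,3-dihydro-1-benzofuran-5-yl]ethanone F7. Heating F7 with 24 in dioxane should release dimethylamine and form the ortho-quinone methide on the benzofuran side, which C3 of 24 captures, coming back to the route at 27. The polarity of the coupling is reversed and the electrophile is generated only on the more valuable partner.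

## Further compounds

F1 | step 5 | N-methoxy-N-methyl-2-(2,4,6-trifluorophenyl)acetamide | CON(C)C(=O)Cc1c(F)cc(F)cc1F
F2 | step 5 | 7-methyl-3-methylidene-1-(2,4,6-trifluorophenyl)oct-6-en-2-one | C=C(CCC=C(C)C)C(=O)Cc1c(F)cc(F)cc1F
F3 | step 9 | (2R)-4,6-difluoro-2-(6-methylhepta-1,5-dien-2-yl)-2,3-dihydro-1-benzofuran-5-carbonitrile | C=C(CCC=C(C)C)[C@H]1Cc2c(F)c(C#N)c(F)cc2O1
F4 | step 9 | (2R)-2-(6-methylhepta-1,5-dien-2-yl)-4,6-bis[2-(trimethylsilyl)ethoxy]-2,3-dihydro-1-benzofuran-5-carbonitrile | C=C(CCC=C(C)C)[C@H]1Cc2c(OCC[Si](C)(C)C)c(C#N)c(OCC[Si](C)(C)C)cc2O1
F5 | step 7 | 1-{2,4,6-trifluoro-3-[(2R)-2-hydroxy-7-methyl-3-methylideneoct-6-en-1-yl]phenyl}ethanone | C=C(CCC=C(C)C)[C@@H](Cc1c(F)cc(F)c(C(C)=O)c1F)O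
F6 | step 10 | 1-[(2R)-2-(6-methylhepta-1,5-dien-2-yl)-4,6-bis(prop-2-en-1-yloxy)-2,3-dihydro-1-benzofuran-5-yl]ethanone | C=C(CCC=C(C)C)[C@H]1Cc2c(OCC=C)c(C(C)=O)c(OCC=C)cc2O1
F7 | step 13 | 1-[(2R)-7-[(dimethylamino)methyl]-4,6-dihydroxy-2-(6-methylhepta-1,5-dien-2-yl)-2,3-dihydro-1-benzofuran-5-yl]ethanone | C=C(CCC=C(C)C)[C@H]1Cc2c(O)c(C(C)=O)c(O)c(CN(C)C)c2O1
A1 | alternative 1 | 1-[(2R)-7-{[6-ethyl-4-(methoxymethoxy)-5-methyl-2-oxopyran-3-yl]methyl}-4,6-bis(methoxymethoxy)-2-[6-methyl-2-(triethylsilyloxy)-1-(trimethylsilyl)hept-5-en-2-yl]-2,3-dihydro-1-benzofuran-5-yl]ethanone | C[Si](C)(C)CC(O[Si](CC)(CC)CC)(CCC=C(C)C)[C@H]1Cc2c(OCOC)c(C(C)=O)c(OCOC)c(Cc3c(OCOC)c(C)c(CC)oc3=O)c2O1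
A2 | alternative 1 | 1-[3-{[6-ethyl-4-(methoxymethoxy)-5-methyl-2-oxo-2H-pyran-3-yl]methyl}-4-iodo-2,6-bis(methoxymethoxy)phenyl]ethanone | CC(=O)c1c(OCOC)cc(I)c(Cc2c(OCOC)c(C)c(CC)oc2=O)c1OCOC
A3 | alternative 1 | triethyl({6-methyl-2-[(2R)-oxiran-2-yl]-1-(trimethylsilyl)hept-5-en-2-yl}oxy)silane | C[Si](C)(C)CC(O[Si](CC)(CC)CC)(CCC=C(C)C)[C@H]1CO1
A4 | alternative 2 | 1-[(2R)-4,6-dihydroxy-2-(6-methylhepta-1,5-dien-2-yl)-2,3-dihydro-1-benzofuran-5-yl]ethanone | C=C(CCC=C(C)C)[C@H]1Cc2c(O)c(C(C)=O)c(O)cc2O1
A5 | alternative 2 | methyl (5R)-2-(2,4-dioxopentyl)-5-(6-methylhepta-1,5-dien-2-yl)-4,5-dihydrofuran-3-carboxylate | C=C(CCC=C(C)C)[C@H]1CC(C(=O)OC)=C(CC(=O)CC(C)=O)O1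
A6 | alternative 3 | 1-[(2R)-6-hydroxy-4-(methoxymethoxy)-2-(6-methylhepta-1,5-dien-2-yl)-2,3-dihydro-1-benzofuran-5-yl]ethanone | C=C(CCC=C(C)C)[C@H]1Cc2c(OCOC)c(C(C)=O)c(O)cc2O1
A7 | alternative 3 | (2R)-4-(methoxymethoxy)-2-(6-methylhepta-1,5-dien-2-yl)-5-(trimethylsilyl)-2,3-dihydro-1-benzofuran-6-yl trifluoromethanesulfonate | C=C(CCC=C(C)C)[C@H]1Cc2c(OCOC)c([Si](C)(C)C)c(OS(=O)(=O)C(F)(F)F)cc2O1
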